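**Retrosynthetic overview**
1. The target comes from its bis-silyl ether. That ether comes from an acyclic tetraene by Z-selective ring-closing metathesis at C1=C10, so the ten-membered ring is formed last.
2. The C8–O ester bond is made with inversion (Mitsunobu). This attaches the Roche-acid side chain and turns the 8S Barbier carbinol into 8R.
3. The C7–C8 bond comes from a zinc Barbier coupling of a 3-(bromomethyl)butenolide with 3-methylbut-3-enal.
4. Key step: the C6–O bond is made by catalytic asymmetric bromolactonisation of a cross-conjugated trienoic acid. This forms the lactone ring first, sets C6 and installs the allylic bromide.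
5. The trienoic acid is built from acrolein, an allenylboronate, AlMe3, formaldehyde and 2-(bromomethyl)acrylic acid.

Atom labels: germacrane numbering is used. The ring is C1–C10, the lactone is C6–O–C12(=O)–C11(=C13)–C7, the ester O is on C8 and the OH is on C2. TBS = tert-butyldimethylsilyl.

Assumption: the sense of induction of a chiral catalyst on these new substrates ((R)-TRIP in step 1, (R)-Me-CBS in a fallback) is taken by analogy; if it proves opposite, the enantiomeric catalyst is used. In step 6 the catalyst pseudoenantiomer is chosen to deliver 15.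

**Step 1**
Reactants: 1 acrolein; 2 allenylboronic acid pinacol ester
Product: 4 (R)-hex-1-en-5-yn-3-ol, via homopropargyl pinacol borate 3 (not isolated)
Conditions: (R)-TRIP phosphoric acid (5 mol %), 4 Å MS, toluene, −20 °C; H2O work-up
Reagents that add atoms: none
Why: Chiral-phosphoric-acid-catalysed asymmetric propargylation: the allenylboronate adds in SE2′ fashion through a closed six-membered transition state held by the phosphate, which gives only the homopropargylic alcohol and sets C2 as R.

**Step 2**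
Reactants: 4 (R)-hex-1-en-5-yn-3-ol
Product: 5 (R)-tert-butyl(hex-1-en-5-yn-3-yloxy)dimethylsilane
Conditions: TBSCl, imidazole, CH2Cl2, 0 → 23 °C
Reagents that add atoms: tert-butyldimethylsilyl chloride, CC(C)(C)[Si](C)(C)Cl
Why: Standard silyl ether formation masks the C2 hydroxyl against the organometallic steps and the later Mitsunobu reaction and does not touch the stereocentre.

**Step 3**
Reactants: 5 (R)-tert-butyl(hex-1-en-5-yn-3-yloxy)dimethylsilane
Product: 8 (2E,5R)-5-(TBSO)-3-methylhepta-2,6-dien-1-ol, via alkenyldimethylalane 6 (not isolated), via lithium alanate 7 (not isolated)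
Conditions: AlMe3 (2.5 equiv), Cp2ZrCl2 (0.25 equiv), CH2Cl2, 0 → 23 °C; volatiles removed; n-BuLi, hexane/THF, −78 → 0 °C; (CH2O)n, 23 °C; 1 M HCl work-up
Reagents that add atoms: trimethylaluminium, C[Al](C)C; paraformaldehyde (as formaldehyde), C=O
Why: Negishi zirconium-catalysed carboalumination adds Me and Al syn with Al at the alkyne terminus, much faster than to the hindered vinyl group, and the alanate is hydroxymethylated with retention, which fixes the E C4=C5 alkene.

**Step 4**
Reactants: 8 (2E,5R)-5-(TBSO)-3-methylhepta-2,6-dien-1-ol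
Product: 9 (2E,5R)-5-(TBSO)-3-methylhepta-2,6-dienal
Conditions: MnO2 (15 equiv), CH2Cl2, 23 °C
Reagents that add atoms: none
Why: Allylic alcohol oxidation with MnO2 is neutral, stops at the enal and leaves the E-alkene, the silyl ether and the vinyl group unchanged.

**Step 5**
Reactants: 9 (2E,5R)-5-(TBSO)-3-methylhepta-2,6-dienal; 10 2-(bromomethyl)acrylic acid
Product: 13 (3E,5E,8R)-8-(TBSO)-6-methyl-2-methylidenedeca-3,5,9-trienoic acid, via phosphonium bromide 11 (not isolated), via ylide carboxylate 12 (not isolated)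
Conditions: 10, PBu3, THF, 0 °C; NaN(SiMe3)2 (2.05 equiv), −78 °C; then 9, −78 → 0 °C; 1 M HCl to pH 4; used at once
Reagents that add atoms: none
Why: Wittig olefination with an allylic trialkylphosphonium ylide, a class that gives E-dienes with enals, builds C6=C7, while the carboxylate switches off the acrylate as a Michael acceptor.

**Step 6**
Reactants: 13 (3E,5E,8R)-8-(TBSO)-6-methyl-2-methylidenedeca-3,5,9-trienoic acid
Product: 15 (5R)-3-(bromomethyl)-5-[(1E,4R)-4-(TBSO)-2-methylhexa-1,5-dien-1-yl]furan-2(5H)-one, via trans-bromolactone 14 (not isolated)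
Conditions: NBS (1.0 equiv), (DHQD)2PHAL or (DHQ)2PHAL (10 mol %, the pseudoenantiomer that gives C6 as R), toluene/CHCl3 2:1, −60 °C, dark; then LiBr (20 mol %), THF, 23 °C
Reagents that add atoms: N-bromosuccinimide, O=C1CCC(=O)N1Br
Why: Proposed new method: catalytic enantioselective 5-endo bromolactonisation of a cross-conjugated 2-methylidene-3,5-dienoic acid followed by an allylic bromide shift; the quinuclidine of the chosen catalyst binds the acid and its conjugate acid activates NBS, Br+ goes to C7 because that diene terminus leaves an allyl cation stabilised at the methyl-bearing C4 end, and the bound carboxylate can reach only C6 (five-membered ring, whereas attack at C4 would need a seven-membered ring holding an E-alkene), so anti addition inside the chiral pocket forms the C6–O bond, sets C6 as R and keeps C4=C5 E; bromide then adds to C13 and expels the C7 bromide (SN2′) because the conjugated endocyclic butenolide with a primary bromide is the more stable allylic isomer, and either isomer would give the same allylzinc in step 8; the closest known reaction types are organocatalytic asymmetric bromolactonisation of alkenoic acids, 1,4-bromolactonisation of conjugated enynes and 5-endo iodolactonisation of 3-alkenoic acids.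

**Step 7**
Reactants: 16 3-methylbut-3-en-1-ol
Product: 17 3-methylbut-3-enal
Conditions: Dess–Martin periodinane, CH2Cl2, 0 °C; filtered and used at once as a solution
Reagents that add atoms: none
Why: Dess–Martin oxidation is fast and base-free, so the β,γ-unsaturated aldehyde is obtained before it can slip into conjugation.

**Step 8**
Reactants: 15 (5R)-3-(bromomethyl)-5-[(1E,4R)-4-(TBSO)-2-methylhexa-1,5-dien-1-yl]furan-2(5H)-one; 17 3-methylbut-3-enal
Product: 19 (4R,5R)-4-[(1S)-1-hydroxy-3-methylbut-3-en-1-yl]-3-methylidene-5-[(1E,4R)-4-(TBSO)-2-methylhexa-1,5-dien-1-yl]oxolan-2-one, via allylzinc bromide 18 (not isolated)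
Conditions: Zn dust, 17 (3 equiv), THF/sat. aq. NH4Cl, 0 → 23 °C
Reagents that add atoms: none
Why: Zinc Barbier allylation: the allylzinc reacts at C7 (SE2′) on the face anti to the C6 side chain through a Zimmerman–Traxler chair in which the ring-locked E-type allyl geometry gives the anti carbinol, so C7 is set as R (trans-lactone) and C8 as S, while the in-plane C6–O bond cannot align for reductive elimination.

**Step 9**
Reactants: 20 methyl (S)-3-hydroxy-2-methylpropanoate
Product: 21 methyl (S)-3-(TBSO)-2-methylpropanoate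
Conditions: TBSCl, imidazole, CH2Cl2, 0 → 23 °C
Reagents that add atoms: tert-butyldimethylsilyl chloride, CC(C)(C)[Si](C)(C)Cl
Why: Standard silylation blocks the primary hydroxyl, which would otherwise be activated itself under Mitsunobu conditions; C2′ (S) comes from the chiral pool.

**Step 10**
Reactants: 21 methyl (S)-3-(TBSO)-2-methylpropanoate
Product: 22 (S)-3-(TBSO)-2-methylpropanoic acid
Conditions: LiOH, THF/MeOH/H2O, 0 → 23 °C; 1 M HCl to pH 4 at 0 °C
Reagents that add atoms: lithium hydroxide, [Li+].[OH-]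
Why: Mild ester saponification at or below room temperature gives the acid without epimerising the α-centre or removing the silyl ether.

**Step 11**
Reactants: 19 (4R,5R)-4-[(1S)-1-hydroxy-3-methylbut-3-en-1-yl]-3-methylidene-5-[(1E,4R)-4-(TBSO)-2-methylhexa-1,5-dien-1-yl]oxolan-2-one; 22 (S)-3-(TBSO)-2-methylpropanoic acid
Product: 24 (1R)-3-methyl-1-{(2R,3R)-4-methylidene-5-oxo-2-[(1E,4R)-4-(TBSO)-2-methylhexa-1,5-dien-1-yl]oxolan-3-yl}but-3-en-1-yl (2S)-3-(TBSO)-2-methylpropanoate, via alkoxyphosphonium carboxylate 23 (not isolated)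
Conditions: PPh3 and DIAD (2 equiv each) premixed, toluene, 0 °C; then 22 (2 equiv) and 19, 0 → 23 °C
Reagents that add atoms: none
Why: Mitsunobu esterification: the carboxylate displaces the C8 oxyphosphonium group in an SN2 reaction, so the C8–O bond forms with inversion (8S to 8R) and the whole side chain arrives in the same operation, while premixing PPh3 with DIAD keeps free phosphine away from the α-methylene lactone.

**Step 12**
Reactants: 24 (the acyclic tetraene ester from step 11)
Product: 25 (3aR,4R,6Z,8R,10E,11aR)-8-(TBSO)-6,10-dimethyl-3-methylidene-2-oxo-2,3,3a,4,5,8,9,11a-octahydrocyclodeca[b]furan-4-yl (2S)-3-(TBSO)-2-methylpropanoate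
Conditions: second-generation Hoveyda–Grubbs catalyst RuCl2(H2IMes)(=CH-C6H4-2-O-i-Pr) (15 mol %), 1,4-benzoquinone (30 mol %), toluene (0.5 mM), 90 °C, argon sparge
Reagents that add atoms: none
Why: Ring-closing metathesis: only the C1 vinyl and the C10 methallyl alkene are metathesis-active (C4=C5 is trisubstituted, C11=C13 is electron-poor and geminally disubstituted), and a ten-membered ring that already holds an E-alkene and a trans-fused lactone should accept the new trisubstituted alkene as the less strained Z isomer.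

**Step 13**
Reactants: 25 (the macrocyclic bis-silyl ether from step 12)
Product: 26 (3aR,4R,6Z,8R,10E,11aR)-8-hydroxy-6,10-dimethyl-3-methylidene-2-oxo-2,3,3a,4,5,8,9,11a-octahydrocyclodeca[b]furan-4-yl (2S)-3-hydroxy-2-methylpropanoate
Conditions: HF·pyridine, pyridine, THF, 0 → 23 °C
Reagents that add atoms: none
Why: Fluoride-driven desilylation in a pyridine-buffered medium removes both TBS groups without touching the esters or the Michael acceptor and without starting a transannular cyclisation of the 1,5-diene.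

**Compound list**
1 | acrolein | C=CC=O | starting material
2 | allenylboronic acid pinacol ester | C=C=CB1OC(C)(C)C(C)(C)O1 | starting material
3 | (R)-2-(hex-1-en-5-yn-3-yloxy)-4,4,5,5-tetramethyl-1,3,2-dioxaborolane | C#CC[C@@H](OB1OC(C)(C)C(C)(C)O1)C=C | intermediate
4 | (R)-hex-1-en-5-yn-3-ol | C#CC[C@@H](O)C=C | intermediate
5 | (R)-tert-butyl(hex-1-en-5-yn-3-yloxy)dimethylsilane | C#CC[C@@H](O[Si](C)(C)C(C)(C)C)C=C | intermediate
6 | [(1E,4R)-4-(TBSO)-2-methylhexa-1,5-dien-1-yl]dimethylalane | C[Al](C)/C=C(\C)C[C@@H](O[Si](C)(C)C(C)(C)C)C=C | intermediate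
7 | lithium butyl[(1E,4R)-4-(TBSO)-2-methylhexa-1,5-dien-1-yl]dimethylalanate | [Li+].CCCC[Al-](C)(C)/C=C(\C)C[C@@H](O[Si](C)(C)C(C)(C)C)C=C | intermediate
8 | (2E,5R)-5-(TBSO)-3-methylhepta-2,6-dien-1-ol | OC/C=C(\C)C[C@@H](O[Si](C)(C)C(C)(C)C)C=C | intermediate
9 | (2E,5R)-5-(TBSO)-3-methylhepta-2,6-dienal | O=C/C=C(\C)C[C@@H](O[Si](C)(C)C(C)(C)C)C=C | intermediate
10 | 2-(bromomethyl)acrylic acid | C=C(CBr)C(=O)O | starting material
11 | tributyl(2-carboxyprop-2-en-1-yl)phosphonium bromide | CCCC[P+](CCCC)(CCCC)CC(=C)C(=O)O.[Br-] | intermediate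
12 | sodium 2-[(tributylphosphoranylidene)methyl]prop-2-enoate | [Na+].[O-]C(=O)C(=C)C=P(CCCC)(CCCC)CCCC | intermediate
13 | (3E,5E,8R)-8-(TBSO)-6-methyl-2-methylidenedeca-3,5,9-trienoic acid | OC(=O)C(=C)/C=C/C=C(\C)C[C@@H](O[Si](C)(C)C(C)(C)C)C=C | intermediate
14 | (4S,5R)-4-bromo-3-methylidene-5-[(1E,4R)-4-(TBSO)-2-methylhexa-1,5-dien-1-yl]oxolan-2-one | C=C1C(=O)O[C@H](/C=C(\C)C[C@@H](O[Si](C)(C)C(C)(C)C)C=C)[C@H]1Br | intermediate
15 | (5R)-3-(bromomethyl)-5-[(1E,4R)-4-(TBSO)-2-methylhexa-1,5-dien-1-yl]furan-2(5H)-one | BrCC1=C[C@@H](/C=C(\C)C[C@@H](O[Si](C)(C)C(C)(C)C)C=C)OC1=O | intermediate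
16 | 3-methylbut-3-en-1-ol | C=C(C)CCO | starting material
17 | 3-methylbut-3-enal | C=C(C)CC=O | intermediate
18 | {(5R)-2-oxo-5-[(1E,4R)-4-(TBSO)-2-methylhexa-1,5-dien-1-yl]-2,5-dihydrofuran-3-yl}methylzinc bromide | Br[Zn]CC1=C[C@@H](/C=C(\C)C[C@@H](O[Si](C)(C)C(C)(C)C)C=C)OC1=O | intermediate
19 | (4R,5R)-4-[(1S)-1-hydroxy-3-methylbut-3-en-1-yl]-3-methylidene-5-[(1E,4R)-4-(TBSO)-2-methylhexa-1,5-dien-1-yl]oxolan-2-one (6R,7R,8S) | C=C1C(=O)O[C@H](/C=C(\C)C[C@@H](O[Si](C)(C)C(C)(C)C)C=C)[C@H]1[C@@H](O)CC(=C)C | intermediate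
20 | methyl (S)-3-hydroxy-2-methylpropanoate | COC(=O)[C@@H](C)CO | starting material
21 | methyl (S)-3-(TBSO)-2-methylpropanoate | COC(=O)[C@@H](C)CO[Si](C)(C)C(C)(C)C | intermediate
22 | (S)-3-(TBSO)-2-methylpropanoic acid | OC(=O)[C@@H](C)CO[Si](C)(C)C(C)(C)C | intermediate
23 | C8-oxytriphenylphosphonium salt of 19 (8S) paired with the carboxylate of 22 | C=C1C(=O)O[C@H](/C=C(\C)C[C@@H](O[Si](C)(C)C(C)(C)C)C=C)[C@H]1[C@@H](O[P+](c2ccccc2)(c3ccccc3)c4ccccc4)CC(=C)C.[O-]C(=O)[C@@H](C)CO[Si](C)(C)C(C)(C)C | intermediate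
24 | (1R)-3-methyl-1-{(2R,3R)-4-methylidene-5-oxo-2-[(1E,4R)-4-(TBSO)-2-methylhexa-1,5-dien-1-yl]oxolan-3-yl}but-3-en-1-yl (2S)-3-(TBSO)-2-methylpropanoate (6R,7R,8R) | C=C1C(=O)O[C@H](/C=C(\C)C[C@@H](O[Si](C)(C)C(C)(C)C)C=C)[C@H]1[C@H](OC(=O)[C@@H](C)CO[Si](C)(C)C(C)(C)C)CC(=C)C | intermediate
25 | (3aR,4R,6Z,8R,10E,11aR)-8-(TBSO)-6,10-dimethyl-3-methylidene-2-oxo-2,3,3a,4,5,8,9,11a-octahydrocyclodeca[b]furan-4-yl (2S)-3-(TBSO)-2-methylpropanoate | C=C1C(=O)O[C@@H]2/C=C(\C)C[C@@H](O[Si](C)(C)C(C)(C)C)/C=C(/C)C[C@@H](OC(=O)[C@@H](C)CO[Si](C)(C)C(C)(C)C)[C@@H]12 | intermediate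
26 | (3aR,4R,6Z,8R,10E,11aR)-8-hydroxy-6,10-dimethyl-3-methylidene-2-oxo-2,3,3a,4,5,8,9,11a-octahydrocyclodeca[b]furan-4-yl (2S)-3-hydroxy-2-methylpropanoate | C=C1C(=O)O[C@@H]2/C=C(\C)C[C@@H](O)/C=C(/C)C[C@@H](OC(=O)[C@@H](C)CO)[C@@H]12 | target

**Step count**
- Total steps: 13.
- Longest linear sequence: 10 (steps 1–6, 8, 11, 12, 13).

**Steps most likely to fail**

**Step 6 (the proposed new step).** The risks are low facial selectivity, bromination of the C4=C5 alkene and Diels–Alder dimerisation of acid 13. The fallback uses only known chemistry. It sets out from enal 9 and comes back at butenolide 15.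
- Vinylmagnesium bromide (THF, −78 °C) gives the C6-epimeric trienols F1.
- MnO2 (CH2Cl2) oxidises them to the cross-conjugated trienone F2.
- (R)-Me-CBS oxazaborolidine with catecholborane (toluene, −78 °C) reduces the ketone to the (3S)-trienol F3.
- DIC and catalytic DMAP (CH2Cl2, 0 °C) couple F3 with acid 10 to the bromomethylacrylate ester F4.
- Ring-closing metathesis with the second-generation Hoveyda–Grubbs catalyst RuCl2(H2IMes)(=CH-C6H4-2-O-i-Pr) (CH2Cl2, 40 °C) joins the acrylate and the monosubstituted vinyl group to give 15.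

**Step 11.** The C8 carbinol is α-branched, so elimination to the C7=C8 diene or acyl transfer with retention may compete with the SN2 reaction. The fallback moves the stereocontrol to the C–C bond and forms the ester with retention. It sets out from bromide 15 and comes back at ester 24.
- (Bu3Sn)2 with Pd2(dba)3 (THF, 23 °C) gives the allylstannane F5.
- BF3·OEt2 with aldehyde 17 (CH2Cl2, −78 °C, KF work-up) reacts through an open antiperiplanar transition state, which favours the syn product. This gives the (8R)-alcohol F6.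
- DIC/DMAP acylation of F6 with acid 22 gives 24.

**Step 12.** The hindered C1 vinyl group next to OTBS and the bulky C8 ester may slow ring closure in favour of dimers, or an E/Z mixture may form. The fallback reverses the order of ring closure and C–O bond formation. It sets out from alcohol 19 and comes back at macrocycle 25.
- The less encumbered free carbinol 19 is cyclised under the same metathesis catalyst to the macrocyclic 8S alcohol F7.
- The Mitsunobu inversion with acid 22 (PPh3/DIAD premixed, toluene) is then run on the ring to give 25.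

**Further compounds**
F1 | step 6 | (4E,7R)-7-(TBSO)-5-methylnona-1,4,8-trien-3-ol, both C3 epimers | C=CC(O)/C=C(\C)C[C@@H](O[Si](C)(C)C(C)(C)C)C=C
F2 | step 6 | (4E,7R)-7-(TBSO)-5-methylnona-1,4,8-trien-3-one | C=CC(=O)/C=C(\C)C[C@@H](O[Si](C)(C)C(C)(C)C)C=C
F3 | step 6 | (3S,4E,7R)-7-(TBSO)-5-methylnona-1,4,8-trien-3-ol | C=C[C@H](O)/C=C(\C)C[C@@H](O[Si](C)(C)C(C)(C)C)C=C
F4 | step 6 | (3S,4E,7R)-7-(TBSO)-5-methylnona-1,4,8-trien-3-yl 2-(bromomethyl)acrylate | C=C(CBr)C(=O)O[C@@H](C=C)/C=C(\C)C[C@@H](O[Si](C)(C)C(C)(C)C)C=C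
F5 | step 11 | (5R)-3-[(tributylstannyl)methyl]-5-[(1E,4R)-4-(TBSO)-2-methylhexa-1,5-dien-1-yl]furan-2(5H)-one | CCCC[Sn](CCCC)(CCCC)CC1=C[C@@H](/C=C(\C)C[C@@H](O[Si](C)(C)C(C)(C)C)C=C)OC1=O
F6 | step 11 | (4R,5R)-4-[(1R)-1-hydroxy-3-methylbut-3-en-1-yl]-3-methylidene-5-[(1E,4R)-4-(TBSO)-2-methylhexa-1,5-dien-1-yl]oxolan-2-one | C=C1C(=O)O[C@H](/C=C(\C)C[C@@H](O[Si](C)(C)C(C)(C)C)C=C)[C@H]1[C@H](O)CC(=C)C
F7 | step 12 | (3aR,4S,6Z,8R,10E,11aR)-8-(TBSO)-4-hydroxy-6,10-dimethyl-3-methylidene-3a,4,5,8,9,11a-hexahydrocyclodeca[b]furan-2(3H)-one | C=C1C(=O)O[C@@H]2/C=C(\C)C[C@@H](O[Si](C)(C)C(C)(C)C)/C=C(/C)C[C@H](O)[C@@H]12
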